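**Assumptions (one line each)**
- Colpol has no sp3 stereocentre, so the "single enantiomer" requirement reduces to the single Z-alkene geometry.
- 4-Bromo-3,5-dihydroxybenzoic acid is taken as a commercial building block.
- Phenols are masked as MOM ethers, because BBr3-type cleavage would also remove the Ar–OMe that must stay.
- Simple reagents that leave no atoms in the product (Pd or Ru catalysts, bases, PPh3, LiAlH4, HCl) are not numbered. Reagents that add non-H atoms are numbered.

## Retrosynthetic overview
1. Colpol comes from global MOM removal of the tris-MOM (Z)-1,4-diarylbut-2-ene (17).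
2. The key step is a kinetically Z-selective Ru-catalysed cross-metathesis of two different allylarenes (9 + 16). It makes the cis C=C and both ArCH2–CH= units in one operation, avoiding alkyne semihydrogenation and Wittig chemistry.
3. Allylarene 9 comes from 3-bromo-4-methoxybenzaldehyde by Dakin oxidation, ortho-iodination, MOM protection and chemoselective Stille allylation of ArI over ArBr.
4. Allylarene 16 comes from 4-bromo-3,5-dihydroxybenzoic acid by tris-MOM protection, reduction, benzylic bromination and vinylation of the benzylic bromide.
5. No rings are formed; both arenes, with their Br and OMe substituents, are present from the start.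

## Forward route

**Step 1**
Reactants: 1 (3-bromo-4-methoxybenzaldehyde); 2 (hydrogen peroxide)
Product: 3 (3-bromo-4-methoxyphenol)
Conditions: 30% aq. H2O2, cat. H2SO4, MeOH, 40 °C
Reagents that add atoms: hydrogen peroxide, OO
Why: Dakin oxidation (Baeyer–Villiger type). The electron-rich aryl group, para to OMe, migrates to give the aryl formate, which methanolysis cleaves to the phenol. Ar–Br and Ar–OMe survive.

**Step 2**
Reactants: 3; 4 (N-iodosuccinimide)
Product: 5 (5-bromo-2-iodo-4-methoxyphenol)
Conditions: NIS, MeCN, cat. TsOH, 0 °C → rt
Reagents that add atoms: N-iodosuccinimide, O=C1CCC(=O)N1I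
Why: Electrophilic aromatic iodination is directed by the OH to its ortho positions. C6 is para to Br and unhindered, whereas C2 is flanked by Br, so the iodine goes to C6 (phenol numbering, giving the 2-iodo product named 5). This places the future allyl carbon para to Br, as in the target.

**Step 3**
Reactants: 5; 6 (chloromethyl methyl ether, MOMCl)
Product: 7 (1-bromo-4-iodo-2-methoxy-5-(methoxymethoxy)benzene)
Conditions: NaH, THF, 0 °C; then MOMCl, 0 °C → rt
Reagents that add atoms: MOMCl, COCCl
Why: Williamson-type O-alkylation gives a base-stable, mild-acid-labile phenol protecting group that is compatible with Pd and Ru catalysis.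

**Step 4**
Reactants: 7; 8 (allyltributylstannane)
Product: 9 (1-allyl-5-bromo-4-methoxy-2-(methoxymethoxy)benzene)
Conditions: Pd(PPh3)4 (5 mol%), LiCl, DMF, 80 °C
Reagents that add atoms: allyltributylstannane, C=CC[Sn](CCCC)(CCCC)CCCC
Why: Stille coupling. Oxidative addition into the C–I bond is much faster than into the electron-rich C–Br bond, so the bromine is retained.

**Step 5**
Reactants: 10 (4-bromo-3,5-dihydroxybenzoic acid); 6 (MOMCl)
Product: 11 (MOM 4-bromo-3,5-bis(methoxymethoxy)benzoate)
Conditions: MOMCl (3.5 equiv), i-Pr2NEt, CH2Cl2, 0 °C → rt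
Reagents that add atoms: MOMCl, COCCl
Why: Alkylation of both phenols and the carboxylate in one step gives the two aryl MOM ethers and a MOM ester.

**Step 6**
Reactants: 11
Product: 12 ((4-bromo-3,5-bis(methoxymethoxy)phenyl)methanol)
Conditions: LiAlH4, THF, 0 °C
Reagents that add atoms: none
Why: Ester reduction. MOM acetals and the hindered Ar–Br are inert at 0 °C, and the MOM alcohol released is removed on work-up.

**Step 7**
Reactants: 12; 13 (carbon tetrabromide)
Product: 14 (2-bromo-5-(bromomethyl)-1,3-bis(methoxymethoxy)benzene)
Conditions: CBr4, PPh3, CH2Cl2, 0 °C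
Reagents that add atoms: carbon tetrabromide, BrC(Br)(Br)Br
Why: Appel reaction converts the benzylic alcohol to the bromide under essentially neutral conditions, so the MOM groups survive. The 3,5-dialkoxybenzyl bromide is not strongly ionising.

**Step 8**
Reactants: 14; 15 (potassium vinyltrifluoroborate)
Product: 16 (5-allyl-2-bromo-1,3-bis(methoxymethoxy)benzene)
Conditions: PdCl2(dppf)·CH2Cl2 (3 mol%), Cs2CO3, THF/H2O 10:1, 70 °C
Reagents that add atoms: potassium vinyltrifluoroborate, C=C[B-](F)(F)F.[K+]
Why: Suzuki–Miyaura coupling of a benzylic bromide with a vinyl trifluoroborate. The benzylic C(sp3)–Br reacts far faster than the di-ortho-alkoxy-hindered, electron-rich aryl bromide, which is retained.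

**Step 9 (key step)**
Reactants: 9 (1 equiv); 16 (2 equiv)
Product: 17 (COc1cc(C/C=C\Cc2cc(OCOC)c(Br)c(OCOC)c2)c(OCOC)cc1Br, tris-MOM colpol)
Conditions: Z-selective cyclometalated Ru-carbene catalyst (adamantyl-chelated nitrato type, 5 mol%), THF, 35 °C, 0.3 M, N2 sweep to remove ethylene
Reagents that add atoms: none (ethylene is lost)
Why: Z-selective cross-metathesis. The chelated NHC forces side-on approach of the olefin, so the metallacyclobutane collapses kinetically to the cis-alkene, setting the Z geometry. Excess 16 suppresses homodimerisation of the more valuable 9. The Z-homodimers of 9 and 16 are separable by chromatography. All phenols are masked, and aryl Br and OMe are inert.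

**Step 10**
Reactants: 17
Product: 18 (colpol)
Conditions: 3 M aq. HCl, THF/MeOH 1:1, 50 °C
Reagents that add atoms: none
Why: Acid-catalysed acetal hydrolysis (MOM removal) releases the three phenols. The Ar–OMe, Ar–Br and the isolated, non-conjugated Z-alkene are untouched under these mild conditions, so the geometry is not scrambled.

## Compound list
1 | 3-bromo-4-methoxybenzaldehyde | COc1ccc(C=O)cc1Br | starting material
2 | hydrogen peroxide | OO | reagent
3 | 3-bromo-4-methoxyphenol | COc1ccc(O)cc1Br | intermediate
4 | N-iodosuccinimide | O=C1CCC(=O)N1I | reagent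
5 | 5-bromo-2-iodo-4-methoxyphenol | COc1cc(I)c(O)cc1Br | intermediate
6 | chloromethyl methyl ether (MOMCl) | COCCl | reagent
7 | 1-bromo-4-iodo-2-methoxy-5-(methoxymethoxy)benzene | COc1cc(I)c(OCOC)cc1Br | intermediate
8 | allyltributylstannane | C=CC[Sn](CCCC)(CCCC)CCCC | reagent
9 | 1-allyl-5-bromo-4-methoxy-2-(methoxymethoxy)benzene | C=CCc1cc(OC)c(Br)cc1OCOC | intermediate
10 | 4-bromo-3,5-dihydroxybenzoic acid | OC(=O)c1cc(O)c(Br)c(O)c1 | starting material
11 | MOM 4-bromo-3,5-bis(methoxymethoxy)benzoate | COCOC(=O)c1cc(OCOC)c(Br)c(OCOC)c1 | intermediate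
12 | (4-bromo-3,5-bis(methoxymethoxy)phenyl)methanol | OCc1cc(OCOC)c(Br)c(OCOC)c1 | intermediate
13 | carbon tetrabromide | BrC(Br)(Br)Br | reagent
14 | 2-bromo-5-(bromomethyl)-1,3-bis(methoxymethoxy)benzene | BrCc1cc(OCOC)c(Br)c(OCOC)c1 | intermediate
15 | potassium vinyltrifluoroborate | C=C[B-](F)(F)F.[K+] | reagent
16 | 5-allyl-2-bromo-1,3-bis(methoxymethoxy)benzene | C=CCc1cc(OCOC)c(Br)c(OCOC)c1 | intermediate
17 | tris-MOM colpol, (Z)-alkene | COc1cc(C/C=C\Cc2cc(OCOC)c(Br)c(OCOC)c2)c(OCOC)cc1Br | intermediate
18 | colpol | COc1cc(C/C=C\Cc2cc(O)c(Br)c(O)c2)c(O)cc1Br | target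

## Totals
- Total steps: 10.
- Longest linear sequence: 6 steps (1 → 3 → 5 → 7 → 9 → 17 → 18).

## Three steps most likely to fail
1. **Step 9 (Z-selective cross-metathesis).** Risks are the statistical cross/homodimer mixture, chelation of Ru by the ortho-OMOM group of 9, and allyl-to-propenyl isomerisation.
   Fallback: drop metathesis and use a Z-selective Wittig reaction built from the same allylarenes.
   - Ozonolysis or OsO4/NaIO4 of 9 gives Ar1CH2CHO.
   - Hydroboration and Appel reaction of 16 give Ar2CH2CH2Br, which is converted to the phosphonium salt.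
   - Under salt-free NaHMDS conditions at −78 °C, the unstabilised ylide and aldehyde give the Z-alkene.
2. **Step 2 (regioselective iodination).** The C2/C5/C6 selectivity of 3 is based on steric and electronic reasoning and could give mixtures.
   Fallback: use a different sequence to place the allyl group.
   - Ortho-formylation of 3 (MgCl2, Et3N, paraformaldehyde), which goes to the unhindered C6, gives 4-bromo-2-hydroxy-5-methoxybenzaldehyde.
   - MOM protection, Wittig reaction with Ph3P=CHOMe, hydrolysis to ArCH2CHO and methylenation with Ph3P=CH2 then give 9.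
3. **Step 8 (benzylic bromide + vinyl-BF3K).** Risks are hydrolysis or homocoupling of the benzylic bromide, and a competing reaction at the hindered Ar–Br.
   Fallback: use one-carbon homologation instead of cross-coupling.
   - Oxidise 12 to the aldehyde (MnO2).
   - Add Ph3P=CHOMe and hydrolyse the enol ether to ArCH2CHO.
   - Methylenate with Ph3P=CH2 to give 16.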